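**Plan**

- Retrosynthesis: the C12–C13 bond is cut first (alkylborane + 3-bromofuran-2(5H)-one), then C8–C9 of ring B (intramolecular SN2′ alkylation), then C1–C10 and C4–C5 of ring A together ([4+2]).
- Enabling feature: in ring A the C19 carboxyl carbon on C4 and C1 stand 1,4. Joined through oxygen they give a 2-oxabicyclo[2.2.2]oct-7-en-3-one, the adduct of a 2-pyrone (C1–C4 plus C19) with the C5=C10 alkene. Because H-5 is trans to CH3-20, that alkene is an (E)-2-methyl-2-enal (C9 = CHO).
- Forward: ring A first (3-methyl-2-pyrone + enal 5). The two helpers are then removed (allylic O–C1 bond by palladium/tin hydride, C2=C3 by hydrogenation). Ring B follows, then the butenolide.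
- Stereochemistry: C10 (absolute) from a chiral boron Lewis acid, C5 from the E alkene, C4 from the pyrone ring and the endo mode (C19 cis to C20), C9 from a chair closure trans-fused to ring A, C8 by equilibration of its ester.

Key step: step 3

Numbering: labdane numbers are used for atoms (C1–C10 decalin, C17 on C8, C18 and C19 on C4, C20 on C10, C11–C16 side chain).

Assumption: the (R)-oxazaborolidinium catalyst is taken to direct the diene to the Si face of the formyl-bearing alkene carbon of 5 (the face that leads to 6); if the sense is the opposite, the (S)-catalyst is used and nothing else changes.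

**Route**

Step 1
Reactants: 1 3-bromo-2H-pyran-2-one
Product: 2 3-methyl-2H-pyran-2-one
Conditions: CH3ZnCl (1.5 equiv), Pd(PPh3)4 (5 mol %), THF, 0 → 25 °C
Reagents that add atoms: methylzinc chloride, C[Zn]Cl
Why: Negishi cross-coupling, in which the C3–Br bond of the pyrone behaves as an α-bromo enoate toward zerovalent palladium and the organozinc is too mild to open the lactone.

Step 2
Reactants: 3 methyl hex-5-enoate; 4 methacrolein (2-methylprop-2-enal)
Product: 5 methyl (5E)-6-methyl-7-oxohept-5-enoate
Conditions: second-generation Grubbs catalyst (3 mol %), 4 (5 equiv), CH2Cl2, 40 °C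
Reagents that add atoms: none
Why: Olefin cross-metathesis of a terminal alkene with methacrolein should give the conjugated trisubstituted enal as the E isomer (thermodynamic control), the geometry that later becomes the trans relation of H-5 and CH3-20.

Step 3
Reactants: 2 3-methyl-2H-pyran-2-one; 5 methyl (5E)-6-methyl-7-oxohept-5-enoate
Product: 6 methyl 4-[(1R,4S,5R,6R)-6-formyl-4,6-dimethyl-3-oxo-2-oxabicyclo[2.2.2]oct-7-en-5-yl]butanoate
Conditions: (R)-1-(2-methylphenyl)-3,3-diphenyltetrahydro-1H,3H-pyrrolo[1,2-c][1,3,2]oxazaborole (20 mol %), HN(SO2CF3)2 (18 mol %), 2 (2.5 equiv), CH2Cl2, −40 → 0 °C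
Reagents that add atoms: none
Why: Proposed new method: a [4+2] cycloaddition of a 2-pyrone with an enal held on a chiral boron Lewis acid, in which C3 of the pyrone (future C4, the position of 2-pyrones that takes up electrophiles because the ring oxygen then carries the charge) bonds to the β-carbon of the activated enal (future C5) and the C1–C10 bond closes in the same asynchronous event; the closest known reaction types are the thermal Diels–Alder reactions of 3-substituted 2-pyrones with acroleins and the oxazaborolidinium-catalysed Diels–Alder reactions of α-methyl-β-alkyl enals with simple dienes. Ring A (C1–C2–C3–C4–C5–C10) closes as a cyclohexene by intermolecular suprafacial [4+2] addition, and the lactone of the pyrone is carried over as the O–C19 bridge between C1 and C4. C5 and C10 take their relative configuration (H-5 trans to CH3-20, C6 trans to C9) from the E alkene of 5, C4 from the fact that C19 is held in the pyrone ring while the formyl group sits endo (under C2–C3), which puts CH3-20 on the side of the O–C19 bridge and so C19 cis to C20, C1 from the bridge (it is a CH2 group later), and C10 in the absolute sense from the catalyst, which covers one face of the s-trans enal. The step needs head-to-tail regioselectivity, which the polarity match and the avoidance of a bond between the two fully substituted carbons (pyrone C3 and the enal α-carbon) secure, endo selectivity, which secondary overlap with the boron-bound formyl group favours and which no CH2 bridge opposes as it does for cyclopentadiene, and face selectivity, which rests on the catalyst. The low temperature keeps the bridged lactone from losing CO2, and the excess of 2 offsets its own reversible binding to boron.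

Step 4
Reactants: 6 methyl 4-[(1R,4S,5R,6R)-6-formyl-4,6-dimethyl-3-oxo-2-oxabicyclo[2.2.2]oct-7-en-5-yl]butanoate
Product: 8 (1S,5S,6R)-5-formyl-6-(4-methoxy-4-oxobutyl)-1,5-dimethylcyclohex-2-ene-1-carboxylic acid, via tributylstannyl ester 7 (not isolated)
Conditions: Pd(PPh3)4 (3 mol %), Bu3SnH (1.2 equiv, slow addition), THF, 20 °C; then 1 M HCl
Reagents that add atoms: none
Why: Palladium-catalysed hydride cleavage of an allylic ester (Tsuji–Trost ionisation followed by hydride transfer from tin): zerovalent palladium ionises the allylic C1–O bond of the bridged lactone and Bu3SnH reduces the π-allyl complex at once to the stannyl ester, which acid cleaves; C4 and C10 carry no hydrogen, so no diene can form by β-hydride loss, the fast hydride transfer is meant to outrun loss of CO2 from the carboxylate, the aldehyde is not reduced, and the position of the remaining double bond (C2=C3 or C1=C2) is without consequence.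

Step 5
Reactants: 8 (1S,5S,6R)-5-formyl-6-(4-methoxy-4-oxobutyl)-1,5-dimethylcyclohex-2-ene-1-carboxylic acid
Product: 9 (1S,2R,3S)-3-formyl-2-(4-methoxy-4-oxobutyl)-1,3-dimethylcyclohexane-1-carboxylic acid
Conditions: H2 (1 atm), Pd/C (10 %), EtOAc, 25 °C
Reagents that add atoms: none
Why: Heterogeneous catalytic hydrogenation removes the ring alkene, the second helper; no stereocentre is formed and the hindered aldehyde and the esters should be untouched at 1 atm.

Step 6
Reactants: 9 (1S,2R,3S)-3-formyl-2-(4-methoxy-4-oxobutyl)-1,3-dimethylcyclohexane-1-carboxylic acid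
Product: 10 4-methoxybenzyl (1S,2R,3S)-3-formyl-2-(4-methoxy-4-oxobutyl)-1,3-dimethylcyclohexane-1-carboxylate
Conditions: 4-MeOC6H4CH2Cl (1.2 equiv), Cs2CO3 (1.5 equiv), (n-Bu)4NI (10 mol %), DMF, 25 °C
Reagents that add atoms: 4-methoxybenzyl chloride, COc1ccc(CCl)cc1
Why: SN2 alkylation of the caesium carboxylate, the standard esterification of a hindered tertiary acid; the aldehyde has no α-hydrogen and cannot enolise, and this ester is chosen because acid later cleaves it by alkyl–oxygen fission without touching the butenolide.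

Step 7
Reactants: 10 4-methoxybenzyl (1S,2R,3S)-3-formyl-2-(4-methoxy-4-oxobutyl)-1,3-dimethylcyclohexane-1-carboxylate
Product: 11 4-methoxybenzyl (1S,2R,3S)-3-(1-hydroxyprop-2-en-1-yl)-2-(4-methoxy-4-oxobutyl)-1,3-dimethylcyclohexane-1-carboxylate (either carbinol epimer)
Conditions: CH2=CHMgBr (1.3 equiv), THF, −78 → −40 °C; aq. NH4Cl
Reagents that add atoms: vinylmagnesium bromide, C=C[Mg]Br
Why: Grignard 1,2-addition to the aldehyde, which at −78 °C is far more reactive than either ester; the configuration of the new carbinol carbon is of no consequence because this carbon (C9) becomes sp2 in step 8.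

Step 8
Reactants: 11 4-methoxybenzyl (1S,2R,3S)-3-(1-hydroxyprop-2-en-1-yl)-2-(4-methoxy-4-oxobutyl)-1,3-dimethylcyclohexane-1-carboxylate
Product: 13 4-methoxybenzyl (1S,2R,3R)-3-[(1E)-3-bromoprop-1-en-1-yl]-2-(4-methoxy-4-oxobutyl)-1,3-dimethylcyclohexane-1-carboxylate, via allylic mesylate 12 (not isolated)
Conditions: CH3SO2Cl (1.2 equiv), Et3N (1.5 equiv), CH2Cl2, −40 °C; then LiBr (5 equiv), THF, −40 → 20 °C
Reagents that add atoms: lithium bromide, [Li+].[Br-]
Why: Mesylation followed by bromide substitution with allylic transposition (SN2′ or ion pair); the neopentyl carbon C9 is closed to direct substitution and allylic bromides equilibrate, so the primary (E)-allylic bromide should result.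

Step 9
Reactants: 13 4-methoxybenzyl (1S,2R,3R)-3-[(1E)-3-bromoprop-1-en-1-yl]-2-(4-methoxy-4-oxobutyl)-1,3-dimethylcyclohexane-1-carboxylate
Product: 14 1-(4-methoxybenzyl) 6-methyl (1S,4aR,5S,6R,8aR)-5-ethenyl-1,4a-dimethyldecahydronaphthalene-1,6-dicarboxylate
Conditions: LiN(SiMe3)2 (1.1 equiv), THF (0.005 M), −78 → 0 °C; then NaOCH3 (0.3 equiv), CH3OH, 25 °C
Reagents that add atoms: none
Why: Intramolecular SN2′ alkylation of an ester enolate (6-exo), in which C8 attacks C9 through a chair-like transition state trans-fused to ring A with the forming vinyl group equatorial, which sets C9 (vinyl β, H α), while C8 is set equatorial (ester α, away from the axial CH3-20) by the methoxide equilibration; closure at C12 (eight-membered ring) and Dieckmann attack on the shielded C19 ester should be slower at low temperature.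

Step 10
Reactants: 14 1-(4-methoxybenzyl) 6-methyl (1S,4aR,5S,6R,8aR)-5-ethenyl-1,4a-dimethyldecahydronaphthalene-1,6-dicarboxylate
Product: 15 4-methoxybenzyl (1S,4aR,5S,6R,8aR)-5-ethenyl-6-(hydroxymethyl)-1,4a-dimethyldecahydronaphthalene-1-carboxylate
Conditions: LiBH4 (2 equiv), CH3OH (2 equiv), THF, 0 → 25 °C
Reagents that add atoms: none
Why: Chemoselective hydride reduction of the unhindered methyl ester; the C19 ester sits on a quaternary carbon in an axial position 1,3 to CH3-20 and should be left, and no stereocentre changes.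

Step 11
Reactants: 15 4-methoxybenzyl (1S,4aR,5S,6R,8aR)-5-ethenyl-6-(hydroxymethyl)-1,4a-dimethyldecahydronaphthalene-1-carboxylate; 16 3-bromofuran-2(5H)-one
Product: 18 4-methoxybenzyl (1S,4aR,5S,6R,8aR)-6-(hydroxymethyl)-1,4a-dimethyl-5-[2-(2-oxo-2,5-dihydrofuran-3-yl)ethyl]decahydronaphthalene-1-carboxylate, via alkylborane 17 (not isolated)
Conditions: 9-BBN (2.5 equiv), THF, 0 → 25 °C; then 16 (1.5 equiv), Pd(dppf)Cl2 (5 mol %), AsPh3 (10 mol %), K3PO4 (3 M aq.), DMF, 25 °C
Reagents that add atoms: none
Why: Anti-Markovnikov hydroboration of the monosubstituted alkene (the hydroxyl group is borylated for the time being) and B-alkyl Suzuki–Miyaura coupling with the α-bromo butenolide under the mild conditions used for α-halo enones; no stereocentre is formed.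

Step 12
Reactants: 18 4-methoxybenzyl (1S,4aR,5S,6R,8aR)-6-(hydroxymethyl)-1,4a-dimethyl-5-[2-(2-oxo-2,5-dihydrofuran-3-yl)ethyl]decahydronaphthalene-1-carboxylate
Product: 19 (1S,4aR,5S,6R,8aR)-6-(hydroxymethyl)-1,4a-dimethyl-5-[2-(2-oxo-2,5-dihydrofuran-3-yl)ethyl]decahydronaphthalene-1-carboxylic acid (target)
Conditions: CF3CO2H/CH2Cl2 (1:4), anisole (5 equiv), 0 °C; then aq. NaHCO3, then acidification to pH 3
Reagents that add atoms: none
Why: Acidolysis of the 4-methoxybenzyl ester by alkyl–oxygen cleavage, which is insensitive to the shielding of the C19 carboxyl; the butenolide and the primary alcohol are stable to CF3CO2H, and any trifluoroacetate of the alcohol is cleaved in the hydrogencarbonate work-up.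

**Compound list**

1 | 3-bromo-2H-pyran-2-one | O=C1OC=CC=C1Br | starting material
2 | 3-methyl-2H-pyran-2-one | CC1=CC=COC1=O | intermediate
3 | methyl hex-5-enoate | C=CCCCC(=O)OC | starting material
4 | methacrolein (2-methylprop-2-enal) | CC(=C)C=O | starting material
5 | methyl (5E)-6-methyl-7-oxohept-5-enoate | O=C/C(C)=C/CCCC(=O)OC | intermediate
6 | methyl 4-[(1R,4S,5R,6R)-6-formyl-4,6-dimethyl-3-oxo-2-oxabicyclo[2.2.2]oct-7-en-5-yl]butanoate (formyl endo; 6-methyl and side chain on the side of the lactone bridge) | C[C@]1(C=O)[C@H]2C=C[C@](C)(C(=O)O2)[C@@H]1CCCC(=O)OC | intermediate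
7 | tributylstannyl (1S,5S,6R)-5-formyl-6-(4-methoxy-4-oxobutyl)-1,5-dimethylcyclohex-2-ene-1-carboxylate | C[C@]1(C=O)CC=C[C@](C)(C(=O)O[Sn](CCCC)(CCCC)CCCC)[C@@H]1CCCC(=O)OC | intermediate
8 | (1S,5S,6R)-5-formyl-6-(4-methoxy-4-oxobutyl)-1,5-dimethylcyclohex-2-ene-1-carboxylic acid | C[C@]1(C=O)CC=C[C@](C)(C(=O)O)[C@@H]1CCCC(=O)OC | intermediate
9 | (1S,2R,3S)-3-formyl-2-(4-methoxy-4-oxobutyl)-1,3-dimethylcyclohexane-1-carboxylic acid | C[C@]1(C=O)CCC[C@](C)(C(=O)O)[C@@H]1CCCC(=O)OC | intermediate
10 | 4-methoxybenzyl (1S,2R,3S)-3-formyl-2-(4-methoxy-4-oxobutyl)-1,3-dimethylcyclohexane-1-carboxylate | C[C@]1(C=O)CCC[C@](C)(C(=O)OCc2ccc(OC)cc2)[C@@H]1CCCC(=O)OC | intermediate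
11 | 4-methoxybenzyl (1S,2R,3S)-3-(1-hydroxyprop-2-en-1-yl)-2-(4-methoxy-4-oxobutyl)-1,3-dimethylcyclohexane-1-carboxylate (carbinol carbon of either configuration) | C[C@]1(C(O)C=C)CCC[C@](C)(C(=O)OCc2ccc(OC)cc2)[C@@H]1CCCC(=O)OC | intermediate
12 | methanesulfonate of 11 (allylic mesylate) | C[C@]1(C(OS(C)(=O)=O)C=C)CCC[C@](C)(C(=O)OCc2ccc(OC)cc2)[C@@H]1CCCC(=O)OC | intermediate
13 | 4-methoxybenzyl (1S,2R,3R)-3-[(1E)-3-bromoprop-1-en-1-yl]-2-(4-methoxy-4-oxobutyl)-1,3-dimethylcyclohexane-1-carboxylate | C[C@]1(/C=C/CBr)CCC[C@](C)(C(=O)OCc2ccc(OC)cc2)[C@@H]1CCCC(=O)OC | intermediate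
14 | 1-(4-methoxybenzyl) 6-methyl (1S,4aR,5S,6R,8aR)-5-ethenyl-1,4a-dimethyldecahydronaphthalene-1,6-dicarboxylate | C[C@]12CCC[C@](C)(C(=O)OCc3ccc(OC)cc3)[C@@H]1CC[C@@H](C(=O)OC)[C@@H]2C=C | intermediate
15 | 4-methoxybenzyl (1S,4aR,5S,6R,8aR)-5-ethenyl-6-(hydroxymethyl)-1,4a-dimethyldecahydronaphthalene-1-carboxylate | C[C@]12CCC[C@](C)(C(=O)OCc3ccc(OC)cc3)[C@@H]1CC[C@@H](CO)[C@@H]2C=C | intermediate
16 | 3-bromofuran-2(5H)-one | O=C1OCC=C1Br | starting material
17 | B-alkyl-9-BBN adduct of 15 at C12, with the C17 oxygen also carrying a 9-borabicyclo[3.3.1]nonan-9-yl group | C[C@]12CCC[C@](C)(C(=O)OCc3ccc(OC)cc3)[C@@H]1CC[C@@H](COB3C4CCCC3CCC4)[C@@H]2CCB3C4CCCC3CCC4 | intermediate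
18 | 4-methoxybenzyl (1S,4aR,5S,6R,8aR)-6-(hydroxymethyl)-1,4a-dimethyl-5-[2-(2-oxo-2,5-dihydrofuran-3-yl)ethyl]decahydronaphthalene-1-carboxylate | C[C@]12CCC[C@](C)(C(=O)OCc3ccc(OC)cc3)[C@@H]1CC[C@@H](CO)[C@@H]2CCC1=CCOC1=O | intermediate
19 | (1S,4aR,5S,6R,8aR)-6-(hydroxymethyl)-1,4a-dimethyl-5-[2-(2-oxo-2,5-dihydrofuran-3-yl)ethyl]decahydronaphthalene-1-carboxylic acid | C[C@]12CCC[C@](C)(C(=O)O)[C@@H]1CC[C@@H](CO)[C@@H]2CCC1=CCOC1=O | target

**Count**

Total steps: 12. Longest linear sequence: 11 steps (1 → 19 through steps 1 and 3–12; equally 3 → 19 through steps 2–12).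

**Steps most likely to fail**

Step 3. The cycloaddition may be too slow at a temperature at which the catalyst still controls the face, the more basic pyrone may hold the boron catalyst, or the endo preference may be weak. The fallback sets out from 2 and 5 and gives up catalyst control for a resolution. The two components are combined without catalyst under 12–15 kbar (CH2Cl2, 25 °C), a known way to bring 2-pyrones to react with sluggish dienophiles while the CO2 bridge is kept. This should give 6 as the racemate, that is together with the enantiomer of 6 F1. The racemate is taken through steps 4 and 5, which adds the enantiomeric stannyl ester F2, the enantiomeric cyclohexene acid F3 and the enantiomeric saturated acid F4. Racemic 9 is then resolved by crystallisation with quinidine or quinine (whichever delivers 9 as the less soluble salt), a tertiary amine that cannot condense with the aldehyde: the salt of 9 F5 is collected and the salt of the enantiomer F6 stays in the mother liquor. Dilute HCl sets the acid free, and the route is rejoined at 9.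

Step 9. The enolate may close with poor face selectivity at C9, or it may acylate the C19 ester instead of displacing bromide. The fallback sets out from 11 and replaces the lithium enolate and the allylic bromide by a neutral palladium π-allyl closure. The alcohol is converted into the allylic methyl carbonate F7 (ClCO2CH3, pyridine, CH2Cl2, 0 °C). The methyl ester is then turned into the ketene silyl acetal F8 (LiN(SiMe3)2, Me3SiCl, THF, −78 °C). Pd2(dba)3 with Ph2PCH2CH2PPh2 in THF at 65 °C should effect the known allylation of a ketene silyl acetal by an allylic carbonate. The π-allyl complex interconverts its two faces, so the closure can run through the lower-lying chair with the vinyl group equatorial, and no free enolate is present. After the methoxide equilibration of step 9 the route is rejoined at 14.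

Step 11. The base-sensitive bromo butenolide may decompose before the hindered alkylborane transfers its alkyl group. The fallback sets out from 15, through the same borane 17, and brings in the lactone ring as a furan. The coupling partner is 3-bromo-2-(trimethylsilyl)furan F9, made from 3-bromofuran with LiN(iPr)2 and Me3SiCl; it is inert to aqueous base. Coupling under the conditions of step 11 should give the 3-alkyl-2-silylfuran F10. Peracetic acid with NaOAc in CH2Cl2 is known to oxidise 2-silylfurans at the silylated carbon and should give the β,γ-unsaturated lactone F11. Et3N moves its double bond into conjugation, and the route is rejoined at 18.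

**Further compounds**

F1 | step 3 | methyl 4-[(1S,4R,5S,6S)-6-formyl-4,6-dimethyl-3-oxo-2-oxabicyclo[2.2.2]oct-7-en-5-yl]butanoate (enantiomer of 6) | C[C@@]1(C=O)[C@@H]2C=C[C@@](C)(C(=O)O2)[C@H]1CCCC(=O)OC
F2 | step 3 | tributylstannyl (1R,5R,6S)-5-formyl-6-(4-methoxy-4-oxobutyl)-1,5-dimethylcyclohex-2-ene-1-carboxylate (enantiomer of 7) | C[C@@]1(C=O)CC=C[C@@](C)(C(=O)O[Sn](CCCC)(CCCC)CCCC)[C@H]1CCCC(=O)OC
F3 | step 3 | (1R,5R,6S)-5-formyl-6-(4-methoxy-4-oxobutyl)-1,5-dimethylcyclohex-2-ene-1-carboxylic acid (enantiomer of 8) | C[C@@]1(C=O)CC=C[C@@](C)(C(=O)O)[C@H]1CCCC(=O)OC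
F4 | step 3 | (1R,2S,3R)-3-formyl-2-(4-methoxy-4-oxobutyl)-1,3-dimethylcyclohexane-1-carboxylic acid (enantiomer of 9) | C[C@@]1(C=O)CCC[C@@](C)(C(=O)O)[C@H]1CCCC(=O)OC
F5 | step 3 | quinidinium or quininium salt of 9 (alkaloid stereochemistry not shown here or in F6) | C[C@]1(C=O)CCC[C@](C)(C(=O)[O-])[C@@H]1CCCC(=O)OC.COc1ccc2nccc(C(C3CC4CC[NH+]3CC4C=C)O)c2c1
F6 | step 3 | quinidinium or quininium salt of the enantiomer of 9 | C[C@@]1(C=O)CCC[C@@](C)(C(=O)[O-])[C@H]1CCCC(=O)OC.COc1ccc2nccc(C(C3CC4CC[NH+]3CC4C=C)O)c2c1
F7 | step 9 | 4-methoxybenzyl (1S,2R,3S)-3-[1-(methoxycarbonyloxy)prop-2-en-1-yl]-2-(4-methoxy-4-oxobutyl)-1,3-dimethylcyclohexane-1-carboxylate | C[C@]1(C(OC(=O)OC)C=C)CCC[C@](C)(C(=O)OCc2ccc(OC)cc2)[C@@H]1CCCC(=O)OC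
F8 | step 9 | ketene methyl trimethylsilyl acetal of the methyl ester of F7 | C[C@]1(C(OC(=O)OC)C=C)CCC[C@](C)(C(=O)OCc2ccc(OC)cc2)[C@@H]1CCC=C(OC)O[Si](C)(C)C
F9 | step 11 | 3-bromo-2-(trimethylsilyl)furan | C[Si](C)(C)c1occc1Br
F10 | step 11 | 4-methoxybenzyl (1S,4aR,5S,6R,8aR)-6-(hydroxymethyl)-1,4a-dimethyl-5-{2-[2-(trimethylsilyl)furan-3-yl]ethyl}decahydronaphthalene-1-carboxylate | C[C@]12CCC[C@](C)(C(=O)OCc3ccc(OC)cc3)[C@@H]1CC[C@@H](CO)[C@@H]2CCc1ccoc1[Si](C)(C)C
F11 | step 11 | 4-methoxybenzyl (1S,4aR,5S,6R,8aR)-6-(hydroxymethyl)-1,4a-dimethyl-5-[2-(2-oxo-2,3-dihydrofuran-3-yl)ethyl]decahydronaphthalene-1-carboxylate | C[C@]12CCC[C@](C)(C(=O)OCc3ccc(OC)cc3)[C@@H]1CC[C@@H](CO)[C@@H]2CCC1C=COC1=O
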